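Assumption: the SMILES is read as the all-E polyene with a cis-(5R,6S)-5,6-diol end group and a (5'R,8'R)-5',8'-furanoid end group; carotenoid numbering is used for the C25 and C40 compounds.

**Retrosynthetic overview**
1. Target 27 ⇐ ring expansion (oxirane → 2,5-dihydrofuran) of the C40 5',6'-epoxide 26; this last step forms the furan ring and sets C8'.
2. 26 ⇐ two Wittig condensations, C15 + C10 + C15: diol-end salt 17 (C11=C12), central dialdehyde 24, epoxide-end salt 20 (C11'=C12').
3. 20 ⇐ epoxy aldehyde 8 (C3 Wittig, vinyl Grignard, Ph3P·HBr). 17 ⇐ ketol 10 + C6 enynol 11 (C6–C7 bond, sets C6), then alkyne → E-alkene.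
4. 10 ⇐ 8 by Baeyer–Villiger excision of C7, so one Sharpless epoxidation of β-cyclogeraniol 6 supplies C5 of both end groups; 6 ⇐ 2-methylcyclohexanone.
5. Ring order: both cyclohexane rings are carried from 2-methylcyclohexanone, the oxirane is made in step 4, the dihydrofuran is made last (step 16). 24 ⇐ protected fumaraldehyde 21 + C3 ylide.

**Route**

Step 1
Reactants: 1 2-methylcyclohexan-1-one
Product: 3 2,2,6-trimethylcyclohexan-1-one (racemic), via 2,6-dimethylcyclohexan-1-one 2 (not isolated)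
Conditions: LiN(iPr)2 (1.05 equiv), THF, −78 °C; MeI, → 0 °C; recool, LiN(iPr)2 (1.2 equiv); MeI, → rt; distil
Reagents that add atoms: iodomethane, CI
Why: Two successive kinetic enolate alkylations (first at the α-CH2, then at an α-methine) converge on the 2,2,6-pattern, after which only one hindered methine is left so over-methylation is slow; the C6 centre is racemic and becomes sp2 in step 3.

Step 2
Reactants: 3 2,2,6-trimethylcyclohexan-1-one
Product: 4 2,4,6-tri(propan-2-yl)-N'-[(1E)-2,2,6-trimethylcyclohexylidene]benzenesulfonohydrazide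
Conditions: ArSO2NHNH2 (1.05 equiv), HCl (cat.), MeOH, rt, 24 h
Reagents that add atoms: 2,4,6-tri(propan-2-yl)benzenesulfonohydrazide, CC(C)c1cc(C(C)C)c(S(=O)(=O)NN)c(C(C)C)c1
Why: Acid-catalysed hydrazone condensation; the bulky sulfonamide nitrogen lies anti to the quaternary carbon and therefore syn to the only α-hydrogen, as the Shapiro reaction needs.

Step 3
Reactants: 4 the arylsulfonylhydrazone
Product: 6 (2,6,6-trimethylcyclohex-1-en-1-yl)methanol (β-cyclogeraniol), via 2,6,6-trimethylcyclohex-1-en-1-yllithium 5 (not isolated)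
Conditions: s-BuLi (2.3 equiv), TMEDA/hexane, −78 → 0 °C; then (CH2O)n, THF, 0 °C → rt; H2O
Reagents that add atoms: formaldehyde (from paraformaldehyde), C=O
Why: Shapiro reaction: the dianion loses sulfinate and N2 to give the tetrasubstituted vinyllithium regiospecifically (single α-hydrogen), which is hydroxymethylated by formaldehyde.

Step 4
Reactants: 6 β-cyclogeraniol
Product: 7 [(1R,6R)-2,2,6-trimethyl-7-oxabicyclo[4.1.0]heptan-1-yl]methanol
Conditions: Ti(OiPr)4 (0.2 equiv), (−)-diethyl D-tartrate [(2S,3S), 0.26 equiv], t-BuOOH (2 equiv), 4 Å MS, CH2Cl2, −20 °C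
Reagents that add atoms: tert-butyl hydroperoxide, CC(C)(C)OO
Why: Sharpless asymmetric epoxidation of a primary allylic alcohol; the D-tartrate titanium complex delivers oxygen to the alkene face opposite to the one that gives (2S,3S)-epoxygeraniol with the L-tartrate, which makes carotenoid C5 R and C6 S-type (both oxirane carbons set here).

Step 5
Reactants: 7 the epoxy alcohol
Product: 8 (1S,6R)-2,2,6-trimethyl-7-oxabicyclo[4.1.0]heptane-1-carbaldehyde
Conditions: (n-Pr4N)RuO4 (5 mol%), N-methylmorpholine N-oxide (1.5 equiv), 4 Å MS, CH2Cl2, rt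
Reagents that add atoms: none
Why: Ley–Griffith oxidation is neutral and stops at the aldehyde; the aldehyde has no α-hydrogen, so nothing can epimerise and the oxirane is untouched.

Step 6
Reactants: 8 the epoxy aldehyde
Product: 10 (2R)-2-hydroxy-2,6,6-trimethylcyclohexan-1-one, via epoxy formate 9 (not isolated)
Conditions: mCPBA (1.5 equiv), CH2Cl2/aq. phosphate buffer (pH 7), 0 °C → rt; then K2CO3 (0.2 equiv), MeOH, 0 °C
Reagents that add atoms: 3-chloroperoxybenzoic acid, OOC(=O)c1cccc(Cl)c1
Why: Baeyer–Villiger oxidation in which the tertiary, oxygen-bearing oxirane carbon migrates with retention in preference to hydrogen (as α-alkoxy aldehydes do); methanolysis of the formate frees an epoxy hemiketal that collapses to the ketone by C6–O cleavage, so the C5–O bond is never broken and C5 stays R.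

Step 7
Reactants: 10 the (R)-ketol; 11 (2E)-3-methylpent-2-en-4-yn-1-ol
Product: 14 (1R,2R)-1-[(3E)-5-hydroxy-3-methylpent-3-en-1-yn-1-yl]-2,6,6-trimethylcyclohexane-1,2-diol, via silyl ether 12 (not isolated), via silylated adduct 13 (not isolated)
Conditions: 10, LiN(SiMe3)2 (1.05 equiv), THF, −78 °C; Me3SiCl (1.05 equiv), → 0 °C; add to 11 (1.6 equiv)/n-BuLi (3.2 equiv), THF, −78 → 0 °C; then K2CO3, MeOH, rt
Reagents that add atoms: none
Why: 1,2-addition of a lithium acetylide to a non-enolisable ketone; the non-chelating silyloxy group sits axial, and Felkin–Anh axial attack anti to it and to the axial C1 methyl puts the new C6–O bond cis to the C5–O bond, which sets C6 as the cis-diol.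

Step 8
Reactants: 14 the alkynyl triol
Product: 15 (1S,2R)-1-[(1E,3E)-5-hydroxy-3-methylpenta-1,3-dien-1-yl]-2,6,6-trimethylcyclohexane-1,2-diol
Conditions: LiAlH4 (3 equiv), THF, 0 → 45 °C; potassium sodium tartrate (aq)
Reagents that add atoms: none
Why: Alkoxide-directed trans-hydroalumination of the tertiary propargylic alcohol gives only the E C7=C8 alkene and leaves both carbinol centres untouched.

Step 9
Reactants: 15 the dienetriol
Product: 17 {(2E,4E)-5-[(1S,2R)-1,2-dihydroxy-2,6,6-trimethylcyclohexyl]-3-methylpenta-2,4-dien-1-yl}(triphenyl)phosphonium bromide, via allylic bromide 16 (not isolated)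
Conditions: PPh3 (1.1 equiv), CBr4 (1.1 equiv), CH2Cl2, −20 → 0 °C; then PPh3 (1.3 equiv), rt; precipitate with Et2O
Reagents that add atoms: triphenylphosphine, c1ccc(cc1)P(c1ccccc1)c1ccccc1; tetrabromomethane, BrC(Br)(Br)Br
Why: Appel bromination takes only the primary allylic alcohol and the excess phosphine quaternises the bromide by SN2, all without acid, so the dienylic tertiary carbinol is not ionised.

Step 10
Reactants: 8 the epoxy aldehyde
Product: 18 (3E)-4-[(1S,6R)-2,2,6-trimethyl-7-oxabicyclo[4.1.0]heptan-1-yl]but-3-en-2-one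
Conditions: Ph3P=CHC(O)CH3 (1.5 equiv), toluene, 90 °C
Reagents that add atoms: 1-(triphenyl-λ5-phosphanylidene)propan-2-one, CC(=O)C=P(c1ccccc1)(c1ccccc1)c1ccccc1
Why: Wittig reaction of a stabilised ylide with a hindered, non-enolisable aldehyde gives the E-enone under neutral conditions.

Step 11
Reactants: 18 the epoxy enone
Product: 19 (1E)-3-methyl-1-[(1S,6R)-2,2,6-trimethyl-7-oxabicyclo[4.1.0]heptan-1-yl]penta-1,4-dien-3-ol (both C3 epimers)
Conditions: vinylmagnesium bromide (1.3 equiv), THF, −30 → 0 °C; H2O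
Reagents that add atoms: vinylmagnesium bromide, C=C[Mg]Br
Why: Grignard 1,2-addition to the methyl ketone; the new carbinol centre is not controlled because it becomes sp2 in step 12.

Step 12
Reactants: 19 the divinyl carbinol
Product: 20 {(2E,4E)-3-methyl-5-[(1S,6R)-2,2,6-trimethyl-7-oxabicyclo[4.1.0]heptan-1-yl]penta-2,4-dien-1-yl}(triphenyl)phosphonium bromide
Conditions: Ph3P·HBr (1.0 equiv), MeOH, 0 °C → rt, dark; crystallise (EtOAc)
Reagents that add atoms: triphenylphosphonium bromide, [PH+](c1ccccc1)(c1ccccc1)c1ccccc1.[Br-]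
Why: Allylic transposition of the SN1' type: the doubly allylic tertiary alcohol ionises under the weakly acidic phosphonium salt far faster than the oxirane, and phosphine captures the pentadienyl cation at the unhindered terminus; the 9E salt is the one that crystallises.

Step 13
Reactants: 21 (2E)-1,1,4,4-tetramethoxybut-2-ene
Product: 24 (2E,4E,6E)-2,7-dimethylocta-2,4,6-trienedial, via fumaraldehyde 22 (not isolated), via (2E,4E)-2-methylhexa-2,4-dienedial 23 (not isolated)
Conditions: sulfonic acid ion-exchange resin (H+ form, cat.), acetone/H2O, rt, filter; then Ph3P=C(CH3)CHO (2.2 equiv), CH2Cl2, rt → 40 °C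
Reagents that add atoms: 2-(triphenyl-λ5-phosphanylidene)propanal, CC(C=O)=P(c1ccccc1)(c1ccccc1)c1ccccc1
Why: Acetal hydrolysis followed by a double Wittig reaction with a formyl-stabilised ylide, which is E-selective and stops at the less electrophilic α-methyl enal termini.

Step 14
Reactants: 20 the epoxide-end C15 salt; 24 the C10 dialdehyde (3 equiv, excess recovered)
Product: 25 (all-E)-(5R,6S)-5,6-epoxy-5,6-dihydro-12'-apo-β-caroten-12'-al
Conditions: 1,2-epoxybutane, 65 °C, dark, Ar
Reagents that add atoms: none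
Why: Wittig mono-olefination with excess dialdehyde in 1,2-epoxybutane, which generates the ylide without strong base and scavenges HBr; the oxirane survives and any Z isomer at the new double bond equilibrates to E at this temperature.

Step 15
Reactants: 17 the diol-end C15 salt; 25 the C25 epoxy aldehyde
Product: 26 (all-E)-(5R,6S,5'R,6'S)-5',6'-epoxy-5,6,5',6'-tetrahydro-β,β-carotene-5,6-diol
Conditions: 1,2-epoxybutane/EtOH, 65 °C, dark, Ar
Reagents that add atoms: none
Why: Second Wittig olefination under the same neutral conditions, which tolerate the free cis-diol and the oxirane and give the all-E C40 chain after thermal Z → E equilibration.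

Step 16
Reactants: 26 the C40 epoxy diol
Product: 27 (all-E)-(5R,6S,5'R,8'R)-5',8'-epoxy-5,6,5',8'-tetrahydro-β,β-carotene-5,6-diol (target)
Conditions: (R)-3,3'-bis(2,4,6-triisopropylphenyl)-1,1'-binaphthyl-2,2'-diyl hydrogen phosphate (5 mol%), toluene, −40 °C, dark, Ar; Et3N quench
Reagents that add atoms: none
Why: Proposed new method: the chiral phosphoric acid hydrogen-bonds and protonates the strained oxirane oxygen, C6'–O heterolysis gives a polyenyl cation held as a contact ion pair with the chiral phosphate that stays hydrogen-bonded to the C5' hydroxyl, and this tethered oxygen closes on C8' (C5'–O never breaks, so 5'R is kept) from the face left open by the catalyst pocket to set 8'R with the chain anti to the C5' methyl, while the weak acid at −40 °C leaves the unstrained C6 carbinol of the diol end un-ionised; the closest known reactions are the achiral-acid 5,6-epoxide to 5,8-furanoid rearrangement of carotenoid epoxides, which gives both C8 epimers, and chiral phosphoric acid ion-pair control of cationic cyclisations. The choice of the (R) catalyst is a proposal: the catalyst antipode is expected to favour 8'S.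

**Compound list**
1 | 2-methylcyclohexan-1-one (racemic) | CC1CCCCC1=O | starting material
2 | 2,6-dimethylcyclohexan-1-one (cis/trans) | CC1CCCC(C)C1=O | intermediate
3 | 2,2,6-trimethylcyclohexan-1-one (racemic) | CC1CCCC(C)(C)C1=O | intermediate
4 | 2,4,6-tri(propan-2-yl)-N'-[(1E)-2,2,6-trimethylcyclohexylidene]benzenesulfonohydrazide | CC1CCCC(C)(C)/C1=N/NS(=O)(=O)c1c(C(C)C)cc(C(C)C)cc1C(C)C | intermediate
5 | 2,6,6-trimethylcyclohex-1-en-1-yllithium | [Li]C1=C(C)CCCC1(C)C | intermediate
6 | (2,6,6-trimethylcyclohex-1-en-1-yl)methanol | OCC1=C(C)CCCC1(C)C | intermediate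
7 | [(1R,6R)-2,2,6-trimethyl-7-oxabicyclo[4.1.0]heptan-1-yl]methanol | OC[C@]1(O2)C(C)(C)CCC[C@]12C | intermediate
8 | (1S,6R)-2,2,6-trimethyl-7-oxabicyclo[4.1.0]heptane-1-carbaldehyde | O=C[C@]1(O2)C(C)(C)CCC[C@]12C | intermediate
9 | (1R,6R)-2,2,6-trimethyl-7-oxabicyclo[4.1.0]heptan-1-yl formate | O=CO[C@]1(O2)C(C)(C)CCC[C@]12C | intermediate
10 | (2R)-2-hydroxy-2,6,6-trimethylcyclohexan-1-one | O=C1C(C)(C)CCC[C@@]1(C)O | intermediate
11 | (2E)-3-methylpent-2-en-4-yn-1-ol | C#C/C(C)=C/CO | starting material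
12 | (2R)-2,6,6-trimethyl-2-[(trimethylsilyl)oxy]cyclohexan-1-one | O=C1C(C)(C)CCC[C@@]1(C)O[Si](C)(C)C | intermediate
13 | (1R,2R)-1-[(3E)-5-hydroxy-3-methylpent-3-en-1-yn-1-yl]-2,6,6-trimethyl-2-[(trimethylsilyl)oxy]cyclohexan-1-ol (present as its lithium alkoxide) | OC/C=C(C)/C#C[C@]1(O)C(C)(C)CCC[C@@]1(C)O[Si](C)(C)C | intermediate
14 | (1R,2R)-1-[(3E)-5-hydroxy-3-methylpent-3-en-1-yn-1-yl]-2,6,6-trimethylcyclohexane-1,2-diol (cis-diol) | OC/C=C(C)/C#C[C@]1(O)C(C)(C)CCC[C@@]1(C)O | intermediate
15 | (1S,2R)-1-[(1E,3E)-5-hydroxy-3-methylpenta-1,3-dien-1-yl]-2,6,6-trimethylcyclohexane-1,2-diol | OC/C=C(C)/C=C/[C@]1(O)C(C)(C)CCC[C@@]1(C)O | intermediate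
16 | (1S,2R)-1-[(1E,3E)-5-bromo-3-methylpenta-1,3-dien-1-yl]-2,6,6-trimethylcyclohexane-1,2-diol | BrC/C=C(C)/C=C/[C@]1(O)C(C)(C)CCC[C@@]1(C)O | intermediate
17 | {(2E,4E)-5-[(1S,2R)-1,2-dihydroxy-2,6,6-trimethylcyclohexyl]-3-methylpenta-2,4-dien-1-yl}(triphenyl)phosphonium bromide | [Br-].c1ccccc1[P+](c1ccccc1)(c1ccccc1)C/C=C(C)/C=C/[C@]1(O)C(C)(C)CCC[C@@]1(C)O | intermediate
18 | (3E)-4-[(1S,6R)-2,2,6-trimethyl-7-oxabicyclo[4.1.0]heptan-1-yl]but-3-en-2-one | CC(=O)/C=C/[C@]1(O2)C(C)(C)CCC[C@]12C | intermediate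
19 | (1E)-3-methyl-1-[(1S,6R)-2,2,6-trimethyl-7-oxabicyclo[4.1.0]heptan-1-yl]penta-1,4-dien-3-ol (C3 epimers) | C=CC(C)(O)/C=C/[C@]1(O2)C(C)(C)CCC[C@]12C | intermediate
20 | {(2E,4E)-3-methyl-5-[(1S,6R)-2,2,6-trimethyl-7-oxabicyclo[4.1.0]heptan-1-yl]penta-2,4-dien-1-yl}(triphenyl)phosphonium bromide | [Br-].c1ccccc1[P+](c1ccccc1)(c1ccccc1)C/C=C(C)/C=C/[C@]1(O2)C(C)(C)CCC[C@]12C | intermediate
21 | (2E)-1,1,4,4-tetramethoxybut-2-ene (fumaraldehyde with both aldehydes protected as dimethyl acetals) | COC(OC)/C=C/C(OC)OC | starting material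
22 | (2E)-but-2-enedial (fumaraldehyde) | O=C/C=C/C=O | intermediate
23 | (2E,4E)-2-methylhexa-2,4-dienedial | O=C/C=C/C=C(C)/C=O | intermediate
24 | (2E,4E,6E)-2,7-dimethylocta-2,4,6-trienedial | O=C/C(C)=C/C=C/C=C(C)/C=O | intermediate
25 | (all-E)-(5R,6S)-5,6-epoxy-5,6-dihydro-12'-apo-β-caroten-12'-al | O=C/C(C)=C/C=C/C=C(C)/C=C/C=C(C)/C=C/[C@]1(O2)C(C)(C)CCC[C@]12C | intermediate
26 | (all-E)-(5R,6S,5'R,6'S)-5',6'-epoxy-5,6,5',6'-tetrahydro-β,β-carotene-5,6-diol | CC(/C=C/C=C(C)/C=C/[C@]1(O)C(C)(C)CCC[C@@]1(C)O)=C\C=C\C=C(C)\C=C\C=C(C)\C=C\[C@]2(O3)C(C)(C)CCC[C@]23C | intermediate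
27 | (all-E)-(5R,6S,5'R,8'R)-5',8'-epoxy-5,6,5',8'-tetrahydro-β,β-carotene-5,6-diol | CC(/C=C/C=C(C)/C=C/[C@]1(O)C(C)(C)CCC[C@@]1(C)O)=C\C=C\C=C(C)\C=C\C=C(/C)[C@H]1C=C2C(C)(C)CCC[C@@]2(C)O1 | target

**Step count and risks**

Total step count: 16. Longest linear sequence: 11 steps (1–9, 15, 16; the branch 1–5, 10–12, 14–16 is equally long).

The three steps most likely to fail:

Step 16 (the new catalytic ring expansion). The risks are poor control at C8' and ionisation of the C6 carbinol of the diol end. The fallback uses known chemistry and moves the ring expansion one stage earlier, where no diol is present. It sets out from 25: HCl (0.01 M) in CHCl3 at 0 °C brings about the classical epoxide to furanoid rearrangement and gives (all-E)-(5R,8R)-5,8-epoxy-5,8-dihydro-12'-apo-β-caroten-12'-al F1 together with its epimer (all-E)-(5R,8S)-5,8-epoxy-5,8-dihydro-12'-apo-β-caroten-12'-al F2. The epimers are separated by preparative HPLC, and F2 is put back under the same acid to re-equilibrate through the common cation and is recycled. F1 is then condensed with salt 17 in 1,2-epoxybutane as in step 15, which comes back to the route at 27.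

Step 6 (Baeyer–Villiger excision of C7). The risk is hydrogen migration to the epoxy acid instead of migration of the oxirane carbon. The fallback replaces the oxidative 1,2-shift by a reductive opening and an alkene cleavage, and it keeps the C5–O bond intact throughout. It sets out from 7: I2, PPh3 and imidazole in CH2Cl2 give (1S,6R)-1-(iodomethyl)-2,2,6-trimethyl-7-oxabicyclo[4.1.0]heptane F3. Zn in EtOH at reflux opens the oxirane reductively to (1R)-1,3,3-trimethyl-2-methylidenecyclohexan-1-ol F4. Ozonolysis (O3, CH2Cl2/MeOH, −78 °C, then Me2S) of the exocyclic alkene comes back to the route at 10.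

Step 12 (phosphonium salt formation under acid next to the oxirane). The risk is acid-induced opening or rearrangement of the epoxide before phosphine capture. The fallback builds the same salt without any acid. It sets out from 18: Horner–Wadsworth–Emmons reaction with (EtO)2P(O)CH2CO2Et and NaH in THF gives ethyl (2E,4E)-3-methyl-5-[(1S,6R)-2,2,6-trimethyl-7-oxabicyclo[4.1.0]heptan-1-yl]penta-2,4-dienoate F5 (the minor 2Z isomer is removed by chromatography). iBu2AlH in CH2Cl2 at −78 °C reduces it to (2E,4E)-3-methyl-5-[(1S,6R)-2,2,6-trimethyl-7-oxabicyclo[4.1.0]heptan-1-yl]penta-2,4-dien-1-ol F6. CBr4 and PPh3, then more PPh3, as in step 9, come back to the route at 20.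

Further compounds
F1 | step 16 | (all-E)-(5R,8R)-5,8-epoxy-5,8-dihydro-12'-apo-β-caroten-12'-al | O=C/C(C)=C/C=C/C=C(C)/C=C/C=C(\C)[C@H]1C=C2C(C)(C)CCC[C@@]2(C)O1
F2 | step 16 | (all-E)-(5R,8S)-5,8-epoxy-5,8-dihydro-12'-apo-β-caroten-12'-al | O=C/C(C)=C/C=C/C=C(C)/C=C/C=C(\C)[C@@H]1C=C2C(C)(C)CCC[C@@]2(C)O1
F3 | step 6 | (1S,6R)-1-(iodomethyl)-2,2,6-trimethyl-7-oxabicyclo[4.1.0]heptane | IC[C@]1(O2)C(C)(C)CCC[C@]12C
F4 | step 6 | (1R)-1,3,3-trimethyl-2-methylidenecyclohexan-1-ol | C=C1C(C)(C)CCC[C@@]1(C)O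
F5 | step 12 | ethyl (2E,4E)-3-methyl-5-[(1S,6R)-2,2,6-trimethyl-7-oxabicyclo[4.1.0]heptan-1-yl]penta-2,4-dienoate | CCOC(=O)/C=C(C)/C=C/[C@]1(O2)C(C)(C)CCC[C@]12C
F6 | step 12 | (2E,4E)-3-methyl-5-[(1S,6R)-2,2,6-trimethyl-7-oxabicyclo[4.1.0]heptan-1-yl]penta-2,4-dien-1-ol | OC/C=C(C)/C=C/[C@]1(O2)C(C)(C)CCC[C@]12C
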